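The dihydrobenzofuran is disconnected across C3–C3a and C2–O1 in the biosynthetic sense: a benzyl-protected quercetin whose only free hydroxyl is O4′ (8) and a feruloyl imide of camphorsultam (13). One Ag2O oxidation joins the two phenoxyl radicals C5′–C8, and O4′–H then adds to the resulting p-quinone methide, so the C–C bond, the C–O bond and both stereocentres arise in a single operation. The step exploits the guaiacyl-type B ring of the finished flavonol (O4′ and its single free ortho carbon C5′, with O3′ blocked so that no benzodioxane can form) and the sultam-bearing C8, which fixes C3; C2 follows trans.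

Key step: step 8

Numbering used below: B-ring positions of the flavonol carry primes (C1′–C6′); the feruloyl chain is C7 (benzylic), C8, C9 (carbonyl); the new ring is O1, C2, C3, C3a, C7a.

Remark: for (1S)-(−)-2,10-camphorsultam the non-chelated s-cis/anti N-enoyl conformer is assumed to expose the Cα-Re face of C8 (3R in 15, 3S in the target); if the opposite sense is found, the enantiomeric sultam, equally available, is used with no other change.

Step 1
Reactants: 1 3-(benzyloxy)-4-hydroxybenzaldehyde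
Product: 2 3-(benzyloxy)-4-(methoxymethoxy)benzaldehyde
Conditions: MOMCl, K2CO3, acetone, 0 °C to rt
Reagents that add atoms: chloromethyl methyl ether, COCCl
Why: Williamson O-alkylation of the phenoxide masks the future ring oxygen O4′ as an acetal that survives the basic and oxidative steps and is later removed by acid without loss of benzyl ethers.

Step 2
Reactants: 2 3-(benzyloxy)-4-(methoxymethoxy)benzaldehyde; 3 1-[2,4-bis(benzyloxy)-6-hydroxyphenyl]ethanone
Product: 4 (E)-2′-hydroxy-4′,6′,3-tris(benzyloxy)-4-(methoxymethoxy)chalcone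
Conditions: KOH, EtOH/THF, rt
Reagents that add atoms: none
Why: Claisen–Schmidt (crossed aldol) condensation of the methyl ketone enolate with the non-enolisable aldehyde, followed by E1cB dehydration, should give the conjugated chalcone with the thermodynamically preferred E geometry.

Step 3
Reactants: 4 (E)-2′-hydroxy-4′,6′,3-tris(benzyloxy)-4-(methoxymethoxy)chalcone
Product: 6 5,7,3′-tri-O-benzyl-4′-O-(methoxymethyl)quercetin, via trans-dihydroflavonol 5 (not isolated)
Conditions: 30% H2O2, aq. NaOH, MeOH/THF, 0 °C to rt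
Reagents that add atoms: hydrogen peroxide, OO
Why: Algar–Flynn–Oyamada reaction, in which nucleophilic epoxidation of the enone, 6-endo opening at the benzylic carbon by the 2′-phenoxide to 5 and dehydrogenation in the alkaline peroxide medium close the pyranone ring and install the 3-OH, the two stereocentres of 5 being lost again.

Step 4
Reactants: 6 5,7,3′-tri-O-benzyl-4′-O-(methoxymethyl)quercetin
Product: 7 3,5,7,3′-tetra-O-benzyl-4′-O-(methoxymethyl)quercetin
Conditions: BnBr, K2CO3, DMF, 50 °C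
Reagents that add atoms: benzyl bromide, BrCc1ccccc1
Why: Williamson O-benzylation of the acidic enolic 3-OH, the only free hydroxyl, gives a 3-alkoxyflavone that cannot be over-oxidised to a flavonol quinone methide in the key step.

Step 5
Reactants: 7 3,5,7,3′-tetra-O-benzyl-4′-O-(methoxymethyl)quercetin
Product: 8 3,5,7,3′-tetra-O-benzylquercetin (4′-OH free)
Conditions: conc. HCl (few equiv), MeOH/THF, 45 °C
Reagents that add atoms: none
Why: Acid-catalysed acetal cleavage (transacetalisation to methanol) should remove the MOM group alone, since aryl benzyl ethers are stable to dilute HCl at this temperature, and frees O4′–H.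

Step 6
Reactants: 9 (E)-4-acetoxy-3-methoxycinnamic acid; 10 (1S)-(−)-2,10-camphorsultam
Product: 12 N-[(E)-4-acetoxy-3-methoxycinnamoyl]-(1S)-2,10-camphorsultam, via acid chloride 11 (not isolated)
Conditions: (COCl)2, cat. DMF, CH2Cl2, 0 °C to rt; evaporate; then 10, NaH, toluene, 0 °C to rt
Reagents that add atoms: none
Why: Acid chloride formation under Vilsmeier-type catalysis and N-acylation of the sodium salt of the sultam attach the auxiliary, the E alkene being untouched and the much less electrophilic aryl acetate surviving at 0 °C.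

Step 7
Reactants: 12 N-[(E)-4-acetoxy-3-methoxycinnamoyl]-(1S)-2,10-camphorsultam
Product: 13 N-[(E)-feruloyl]-(1S)-2,10-camphorsultam
Conditions: pyrrolidine (1.1 equiv), CH2Cl2, 0 °C
Reagents that add atoms: none
Why: Chemoselective aminolysis of the phenolic acetate, an aryl ester being a far better acyl donor towards pyrrolidine than the conjugated N-acylsultam, should free the phenol only.

Step 8
Reactants: 8 3,5,7,3′-tetra-O-benzylquercetin (4′-OH free); 13 N-[(E)-feruloyl]-(1S)-2,10-camphorsultam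
Product: 15 (2R,3R)-trans-dihydrobenzofuran-3-carbonyl sultam, via p-quinone methide 14 (not isolated)
Conditions: Ag2O (2.5 equiv), toluene/acetone 2:1, rt, dark; 13 added slowly to 8 (2 equiv)
Reagents that add atoms: none
Why: Ag2O oxidises both phenols to phenoxyl radicals; the feruloyl radical carries spin at C8 (α to the imide carbonyl) and the radical of 8 at C5′, the only free position ortho to O4′, so radical–radical C8–C5′ coupling and tautomerisation of the B-ring dienone give p-quinone methide 14. The closest known reaction type is the Ag2O dehydrodimerisation of ferulic esters and amides to trans-2-aryl-2,3-dihydrobenzofuran-3-carbonyl compounds (8–5 coupling), known also with chiral N-feruloyl auxiliaries and run here as a cross-coupling. The dihydrobenzofuran ring closes by 5-exo-trig conjugate (1,6-) addition of O4′–H to C7 of the quinone methide, which restores the guaiacyl arene. C3 (the former C8) is set in the C–C coupling by the sultam, which shields one face of C8 in the s-cis/anti N-enoyl conformer; C2 is set in the reversible ring closure under substrate control, the aryl group ending trans to the C3 acyl group. The step needs C5′–C8 coupling in preference to O–C8 coupling and homo-coupling: the O3′-benzyl group excludes a benzodioxane, the O3-benzyl group blocks oxidation through the flavonol enol, and slow addition of 13 to excess 8 disfavours feruloyl dimerisation. The C3-epimeric trans product is a diastereomer of 15 and should be removable by chromatography or crystallisation at this stage.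

Step 9
Reactants: 15 (2R,3R)-trans-dihydrobenzofuran-3-carbonyl sultam
Product: 16 3,5,7,7″-tetra-O-benzyl-2,3-dehydrosilychristin (benzofuran 7-O and flavonol 3,5,7-O benzylated)
Conditions: LiBH4, THF, MeOH (2 equiv), 0 °C
Reagents that add atoms: none
Why: Reductive cleavage of the N-acylsultam by borohydride (addition to the activated imide-type carbonyl, collapse and second reduction) should give the primary alcohol and the recoverable auxiliary, the chromone carbonyl being a far less electrophilic vinylogous ester and C3 being untouched (its descriptor changes from R to S only through the priority change).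

Step 10
Reactants: 16 3,5,7,7″-tetra-O-benzyl-2,3-dehydrosilychristin
Product: 17 2,3-dehydrosilychristin
Conditions: H2 (1 atm), 10% Pd/C, EtOAc/MeOH, rt
Reagents that add atoms: none
Why: Catalytic hydrogenolysis of the four aryl benzyl ethers under mild conditions, under which the cyclic secondary benzylic C2–O1 bond and the tetrasubstituted chromone C2=C3 bond are expected to persist as in the debenzylation of benzylated flavan-3-ols, should liberate the target without touching either stereocentre.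

Compound list
1 | 3-(benzyloxy)-4-hydroxybenzaldehyde | O=Cc1ccc(O)c(OCc2ccccc2)c1 | starting material
2 | 3-(benzyloxy)-4-(methoxymethoxy)benzaldehyde | COCOc1ccc(C=O)cc1OCc1ccccc1 | intermediate
3 | 1-[2,4-bis(benzyloxy)-6-hydroxyphenyl]ethanone | CC(=O)c1c(O)cc(OCc2ccccc2)cc1OCc1ccccc1 | starting material
4 | (E)-1-[2,4-bis(benzyloxy)-6-hydroxyphenyl]-3-[3-(benzyloxy)-4-(methoxymethoxy)phenyl]prop-2-en-1-one | COCOc1ccc(/C=C/C(=O)c2c(O)cc(OCc3ccccc3)cc2OCc2ccccc2)cc1OCc1ccccc1 | intermediate
5 | (±)-trans-5,7-bis(benzyloxy)-2-[3-(benzyloxy)-4-(methoxymethoxy)phenyl]-3-hydroxychroman-4-one (racemic, drawn without configuration; not isolated) | COCOc1ccc(C2Oc3cc(OCc4ccccc4)cc(OCc4ccccc4)c3C(=O)C2O)cc1OCc1ccccc1 | intermediate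
6 | 5,7-bis(benzyloxy)-2-[3-(benzyloxy)-4-(methoxymethoxy)phenyl]-3-hydroxy-4H-chromen-4-one | COCOc1ccc(-c2oc3cc(OCc4ccccc4)cc(OCc4ccccc4)c3c(=O)c2O)cc1OCc1ccccc1 | intermediate
7 | 3,5,7-tris(benzyloxy)-2-[3-(benzyloxy)-4-(methoxymethoxy)phenyl]-4H-chromen-4-one | COCOc1ccc(-c2oc3cc(OCc4ccccc4)cc(OCc4ccccc4)c3c(=O)c2OCc2ccccc2)cc1OCc1ccccc1 | intermediate
8 | 3,5,7-tris(benzyloxy)-2-[3-(benzyloxy)-4-hydroxyphenyl]-4H-chromen-4-one | Oc1ccc(-c2oc3cc(OCc4ccccc4)cc(OCc4ccccc4)c3c(=O)c2OCc2ccccc2)cc1OCc1ccccc1 | intermediate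
9 | (E)-3-(4-acetoxy-3-methoxyphenyl)prop-2-enoic acid | COc1cc(/C=C/C(=O)O)ccc1OC(C)=O | starting material
10 | (1S)-(−)-2,10-camphorsultam [(2R)-bornane-10,2-sultam] | CC1(C)[C@@H]2CC[C@]13CS(=O)(=O)N[C@@H]3C2 | starting material
11 | (E)-3-(4-acetoxy-3-methoxyphenyl)prop-2-enoyl chloride (not isolated) | COc1cc(/C=C/C(=O)Cl)ccc1OC(C)=O | intermediate
12 | N-[(E)-3-(4-acetoxy-3-methoxyphenyl)prop-2-enoyl]-(2R)-bornane-10,2-sultam | CC1(C)[C@@H]2CC[C@]13CS(=O)(=O)N(C(=O)/C=C/c4ccc(OC(C)=O)c(OC)c4)[C@@H]3C2 | intermediate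
13 | N-[(E)-3-(4-hydroxy-3-methoxyphenyl)prop-2-enoyl]-(2R)-bornane-10,2-sultam | CC1(C)[C@@H]2CC[C@]13CS(=O)(=O)N(C(=O)/C=C/c4ccc(O)c(OC)c4)[C@@H]3C2 | intermediate
14 | p-quinone methide from C5′–C8 coupling: N-acylsultam of 2-{3-(benzyloxy)-2-hydroxy-5-[3,5,7-tris(benzyloxy)-4-oxo-4H-chromen-2-yl]phenyl}-3-(3-methoxy-4-oxocyclohexa-2,5-dien-1-ylidene)propanoic acid, C8 configured as C3 of 15, exocyclic alkene geometry not defined (not isolated) | CC1(C)[C@@H]2CC[C@]13CS(=O)(=O)N(C(=O)[C@@H](C=C4C=CC(=O)C(OC)=C4)c4cc(-c5oc6cc(OCc7ccccc7)cc(OCc7ccccc7)c6c(=O)c5OCc5ccccc5)cc(OCc5ccccc5)c4O)[C@@H]3C2 | intermediate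
15 | N-{(2R,3R)-7-(benzyloxy)-2-(4-hydroxy-3-methoxyphenyl)-5-[3,5,7-tris(benzyloxy)-4-oxo-4H-chromen-2-yl]-2,3-dihydro-1-benzofuran-3-carbonyl}-(2R)-bornane-10,2-sultam (2,3-trans) | CC1(C)[C@@H]2CC[C@]13CS(=O)(=O)N(C(=O)[C@@H]4c5cc(-c6oc7cc(OCc8ccccc8)cc(OCc8ccccc8)c7c(=O)c6OCc6ccccc6)cc(OCc6ccccc6)c5O[C@H]4c4ccc(O)c(OC)c4)[C@@H]3C2 | intermediate
16 | 3,5,7-tris(benzyloxy)-2-[(2R,3S)-7-(benzyloxy)-2-(4-hydroxy-3-methoxyphenyl)-3-(hydroxymethyl)-2,3-dihydro-1-benzofuran-5-yl]-4H-chromen-4-one | COc1cc([C@@H]2Oc3c(OCc4ccccc4)cc(-c4oc5cc(OCc6ccccc6)cc(OCc6ccccc6)c5c(=O)c4OCc4ccccc4)cc3[C@H]2CO)ccc1O | intermediate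
17 | 2,3-dehydrosilychristin: 3,5,7-trihydroxy-2-[(2R,3S)-7-hydroxy-2-(4-hydroxy-3-methoxyphenyl)-3-(hydroxymethyl)-2,3-dihydro-1-benzofuran-5-yl]-4H-chromen-4-one | COc1cc([C@@H]2Oc3c(O)cc(-c4oc5cc(O)cc(O)c5c(=O)c4O)cc3[C@H]2CO)ccc1O | target

Total step count: 10
Longest linear sequence: 8 steps (steps 1–5 and 8–10)

Steps most likely to fail

Step 8. Homo-dimerisation of the feruloyl radical and O4′–C8 coupling may outrun the C5′–C8 cross-coupling, and facial discrimination at C8 may be modest. The fallback replaces radical coupling by a directed carbenoid C–H insertion. It sets out from 8 and returns to the route at 17.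
- Ortho-iodination of the phenoxide of 8 (I2, KI, NaHCO3, THF/H2O), which is far more reactive than the neutral dialkoxy A ring, should give 3,5,7-tris(benzyloxy)-2-[3-(benzyloxy)-4-hydroxy-5-iodophenyl]-4H-chromen-4-one F1.
- O-alkylation with 4-(benzyloxy)-3-methoxybenzyl chloride (K2CO3, DMF) should give the benzylic aryl ether F2.
- Palladium-catalysed coupling of the aryl iodide with methyl diazoacetate (Pd(PPh3)4, Ag2CO3, Et3N, toluene) should give the methyl aryldiazoacetate F3.
- Enantioselective intramolecular 1,5 C–H insertion of the rhodium carbenoid into the benzylic ether C–H bond (Rh2(S-PTTL)4 or its antipode, whichever delivers 2R) should close the dihydrobenzofuran as the cis-(2R,3S) methyl ester F4.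
- NaOMe/MeOH should epimerise C3 to the trans-(2R,3R) methyl ester F5.
- LiBH4 should give the penta-O-benzyl alcohol F6, and hydrogenolysis (H2, Pd/C) of its five benzyl ethers leads to 17.

Step 3. The 2′-phenoxide may open the chalcone epoxide at the α-carbon (5-exo), favoured by the 6′-alkoxy group, and so divert material to the aurone. The fallback separates ring closure from C3 oxygenation. It sets out from 4 and returns at 6.
- Iodine-catalysed oxidative cyclisation (cat. I2, DMSO, 110 °C) should give 5,7-bis(benzyloxy)-2-[3-(benzyloxy)-4-(methoxymethoxy)phenyl]-4H-chromen-4-one F7.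
- Epoxidation of the flavone C2=C3 bond with dimethyldioxirane (acetone/CH2Cl2, 0 °C) and opening of the epoxide with cat. TsOH should give flavonol 6.

Step 9. Base-induced β-elimination of the C2 aryloxide (ring opening) or epimerisation at C3 may occur before hydride delivery, and hydride may attack the chromone. The fallback removes the auxiliary hydrolytically and then reduces with an electrophilic hydride. It sets out from 15 and returns at 16.
- LiOH/H2O2 (THF/H2O, 0 °C) should cleave the sultam to (2R,3R)-7-(benzyloxy)-2-(4-hydroxy-3-methoxyphenyl)-5-[3,5,7-tris(benzyloxy)-4-oxo-4H-chromen-2-yl]-2,3-dihydro-1-benzofuran-3-carboxylic acid F8.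
- BH3·SMe2 (THF, 0 °C) should reduce the carboxylic acid selectively to 16.

Further compounds
F1 | step 8 | 3,5,7-tris(benzyloxy)-2-[3-(benzyloxy)-4-hydroxy-5-iodophenyl]-4H-chromen-4-one | Oc1c(I)cc(-c2oc3cc(OCc4ccccc4)cc(OCc4ccccc4)c3c(=O)c2OCc2ccccc2)cc1OCc1ccccc1
F2 | step 8 | 3,5,7-tris(benzyloxy)-2-{3-(benzyloxy)-4-[4-(benzyloxy)-3-methoxybenzyloxy]-5-iodophenyl}-4H-chromen-4-one | COc1cc(COc2c(I)cc(-c3oc4cc(OCc5ccccc5)cc(OCc5ccccc5)c4c(=O)c3OCc3ccccc3)cc2OCc2ccccc2)ccc1OCc1ccccc1
F3 | step 8 | methyl 2-diazo-2-{3-(benzyloxy)-2-[4-(benzyloxy)-3-methoxybenzyloxy]-5-[3,5,7-tris(benzyloxy)-4-oxo-4H-chromen-2-yl]phenyl}acetate | COC(=O)C(=[N+]=[N-])c1cc(-c2oc3cc(OCc4ccccc4)cc(OCc4ccccc4)c3c(=O)c2OCc2ccccc2)cc(OCc2ccccc2)c1OCc1ccc(OCc2ccccc2)c(OC)c1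
F4 | step 8 | methyl (2R,3S)-cis-7-(benzyloxy)-2-[4-(benzyloxy)-3-methoxyphenyl]-5-[3,5,7-tris(benzyloxy)-4-oxo-4H-chromen-2-yl]-2,3-dihydro-1-benzofuran-3-carboxylate | COc1cc([C@@H]2Oc3c(OCc4ccccc4)cc(-c4oc5cc(OCc6ccccc6)cc(OCc6ccccc6)c5c(=O)c4OCc4ccccc4)cc3[C@@H]2C(=O)OC)ccc1OCc1ccccc1
F5 | step 8 | methyl (2R,3R)-trans-7-(benzyloxy)-2-[4-(benzyloxy)-3-methoxyphenyl]-5-[3,5,7-tris(benzyloxy)-4-oxo-4H-chromen-2-yl]-2,3-dihydro-1-benzofuran-3-carboxylate | COc1cc([C@@H]2Oc3c(OCc4ccccc4)cc(-c4oc5cc(OCc6ccccc6)cc(OCc6ccccc6)c5c(=O)c4OCc4ccccc4)cc3[C@H]2C(=O)OC)ccc1OCc1ccccc1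
F6 | step 8 | 3,5,7-tris(benzyloxy)-2-{(2R,3S)-7-(benzyloxy)-2-[4-(benzyloxy)-3-methoxyphenyl]-3-(hydroxymethyl)-2,3-dihydro-1-benzofuran-5-yl}-4H-chromen-4-one | COc1cc([C@@H]2Oc3c(OCc4ccccc4)cc(-c4oc5cc(OCc6ccccc6)cc(OCc6ccccc6)c5c(=O)c4OCc4ccccc4)cc3[C@H]2CO)ccc1OCc1ccccc1
F7 | step 3 | 5,7-bis(benzyloxy)-2-[3-(benzyloxy)-4-(methoxymethoxy)phenyl]-4H-chromen-4-one | COCOc1ccc(-c2cc(=O)c3c(OCc4ccccc4)cc(OCc4ccccc4)cc3o2)cc1OCc1ccccc1
F8 | step 9 | (2R,3R)-7-(benzyloxy)-2-(4-hydroxy-3-methoxyphenyl)-5-[3,5,7-tris(benzyloxy)-4-oxo-4H-chromen-2-yl]-2,3-dihydro-1-benzofuran-3-carboxylic acid | COc1cc([C@@H]2Oc3c(OCc4ccccc4)cc(-c4oc5cc(OCc6ccccc6)cc(OCc6ccccc6)c5c(=O)c4OCc4ccccc4)cc3[C@H]2C(=O)O)ccc1O
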